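The readings stem from a simulated flask on assumed constants, noise included.

If the partner is paid out twice, once when substrate becomes intermediate A and again when intermediate A goes on through target to over-reaction product, then I can reckon this flask from its charge.

| flask | substrate | partner | remark | time |
|---|---|---|---|---|
| beta | 0.50 M | 0.84 M | run made earlier |  |
| epsilon | 0.50 M | 1.3 M | run made earlier |  |
| flask | 0.50 M | 0.600 M |  | 15 h |

- beta (time / h: intermediate A / %, target / %): 1.00: 37.1, 1.1; 2.00: 28.1, 0; 3.00: 25.5, 0.8; 6.00: 25.0, 0.5; 12.0: 21.8, 0
- epsilon (time / h: intermediate A / %, target / %): 2.50: 3.0, 0; 5.00: 0.3, 0; 8.00: 0, 1.5; 10.0: 0.3, 0; 12.0: 0.6, 0

(readings scatter by 1 percentage point)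

- candidate steps: substrate + partner -> intermediate A; intermediate A <-> intermediate B; partner + intermediate A -> target; target -> over-reaction product
- the reaction counts as stopped when no species that holds the substrate changes by six tenths of a point or more over the second half of the time

- which holds at 15 h: what has brought the reaction to rest, or that it has not come to rest (it is still moving / the partner has run out first / forward and back rates have come level)
- how much intermediate A there is at 15 h, in percent of the substrate charged

How much substrate escapes the second payment? The pool, two minus the equivalents of partner, is the share of charged substrate still held in intermediate A and intermediate B once substrate and partner are both used up; in this flask it is 80.0%. The earlier runs fit that reading: the pool is 32.0% in beta, where intermediate A levels off, and −60.0% in epsilon, where its readings lie within the scatter of zero from 5.00 h on.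

How much of the pool shows as intermediate A? Beta's last two readings average 73.1% of its pool, so I take that share here and get 58.5%.

Does this flask stop by the asked time? Its partner, the limiting reagent, stands at 0.600 M against the 1.00 M that full conversion wants, and beta's readings of intermediate A go from 37.1% at 1.00 h to 25.0% at 6.00 h and 21.8% at 12.0 h, a time shorter than the one asked here, so I answer that the partner ends it.

The forecast gives the partner has run out first and 55%, a little below my figure, holding that “the partner again runs out”.

The flask gives the partner has run out first, with 56.1% of intermediate A, and its partner stands at 0% of its charge.

    substrate + partner → intermediate A (k = 0.842 M⁻¹ min⁻¹)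
    intermediate A ⇌ intermediate B (K = 0.360, k = 0.0236 min⁻¹)
    partner + intermediate A → target (k = 0.0833 M⁻¹ min⁻¹)
    target → over-reaction product (k = 0.142 min⁻¹)

The pool needs one correction here: 1.8% of substrate remains, and subtracting twice that from the pool gives 76.4%, against 76.3% in intermediate A and intermediate B together. In the neighbour flask with 1.5 M of partner, the pool is −100%, so I expect no intermediate A there and 33.3% of the partner unused. That neighbour computes to 0% of intermediate A, 100% of over-reaction product and 33% of its partner left.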